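Compound numbers 1–29 are those used in the steps and in the compound list; 29 is the target. Atom labels follow flavone numbering: ring A = C4a, C5–C8, C8a; ring C = O1, C2, C3, C4; ring B = C1′–C6′.

## Analysis of the target

The target is a pentacyclic flavone. Ring A is a phloroglucinol-type benzene, ring C the pyranone, and ring B a resorcinol-type benzene on C2. A seven-membered oxepine ties C3 to O2′ through a CH2–CH(O) unit, and a 2,2-dimethyl-2H-pyran is fused at C7–C8 with its oxygen on C7 (angular fusion). The only stereocentre is the oxepine carbon that carries the aryl ether oxygen and the 2-hydroxypropan-2-yl group; it is (R) and has no neighbouring centre to relay from. The sensitive groups are the chromene double bond (acid, hydrogenation, electrophiles), the tertiary alcohol (dehydration) and two phenols, one of them chelated to the C4 carbonyl. Three things make the synthesis hard. The stereocentre lies between a hindered aryl ether oxygen and a fully substituted carbinol, so making its C–O bond by substitution is unattractive. Ring A has two oxygens ortho to the future C4 carbonyl, and only closure through the one next to the pyran carbon gives the angular isomer. The last deprotection must spare the chromene and the carbinol. The strategy rests on the CH2–CH(O) bond of the oxepine. If the carbinol is read as an ester plus two methyl nucleophiles, the CH(O) carbon is the α-carbon of a ring B aryloxyacetate. The CH2 on C3 is then the exocyclic methylene of a Morita–Baylis–Hillman adduct of a ring B aldehyde (its carbonyl carbon becomes C2) and a ring A aryl vinyl ketone (carbonyl carbon C4, α-carbon C3). Joining the carbinol oxygen of that adduct to the aryloxyacetate as a lactone makes the bond formation an intramolecular enolate Claisen rearrangement that hands the carbinol configuration to the new centre.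

## Retrosynthetic reasoning

**29 ⇐ 28.** The two phenolic O–H bonds are uncovered last, from the bis(allyl ether) 28. Allyl is chosen because a zerovalent palladium catalyst with an amine acceptor removes it under neutral conditions. Acid-labile or hydrogenolysable groups would put the chromene double bond and the tertiary alcohol at risk at this stage.

**28 ⇐ 26 + 27.** The two C–CH3 bonds of the carbinol are cut, giving methyl ester 26 and methyllithium 27. This is placed late because the ring A ketone then exists only as the vinylogous ester carbonyl of ring C, the least electrophilic form it takes in the route. The gain is that the stereogenic carbon becomes the α-carbon of a carboxyl derivative and so comes within reach of enolate chemistry. The forward step must add twice without enolising that carbon.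

**26 ⇐ 25 ⇐ 23 ⇐ 21 + 22.** The O1–C2 bond and the C2=C3 unsaturation are removed. Flavone 26 comes from flavanone 25 by loss of two hydrogens to a quinone. Flavanone 25 is the oxa-Michael adduct of hydroxychalcone 24, which is freed from methoxymethyl ether 23. The ring A ketone of 23 has two ortho oxygens and only the one next to the pyran carbon may close ring C. That oxygen therefore carries the acid-labile methoxymethyl group and the other carries allyl. Ester 23 is made from acid 21 with 22.

**21 ⇐ 18 (key disconnection).** The CH2–CH(O) bond of the oxepine in 21 is cut. It is chosen over the aryl ether C–O bond and the C2–C1′ bond because it is the only ring bond whose formation can create the stereocentre under control of a centre that is easy to set. In the retro-[3,3] sense the carboxyl oxygen is reattached to the chalcone β-carbon and the alkene returns to the exocyclic position. The result is lactone 18, a seven-membered aryloxyacetate ester of an allylic, benzylic carbinol. Rearrangements of this kind are usually counted as ring contractions, but here the ring size stays at seven: the ring oxygen and the carbonyl carbon leave as the carboxyl group and the two alkene carbons enter. One operation thus forms the oxepine, the cyclic chalcone with the aroyl group on the right carbon, the carboxyl handle for the carbinol, and the stereocentre. The forward reaction must enolise the lactone and bond the enolate carbon to the methylene terminus on the face fixed by the tether.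

**18 ⇐ 17 ⇐ 16.** The acyl–oxygen bond of the lactone is cut to hydroxy acid 17, which comes from ethyl ester 16 by hydrolysis. Closing the ring at the acyl carbon leaves the carbinol C–O bond alone, so the (S) configuration of 16 passes unchanged into 18.

**16 ⇐ 5 + 15.** The bond between the carbinol carbon and the α-carbon of the enone is the Morita–Baylis–Hillman bond. It joins ring B aldehyde 5 to ring A vinyl ketone 15 and is the convergent step. The forward reaction has to set the (S) carbinol.

**5 ⇐ 3 + 4; 3 ⇐ 1 + 2.** Two ether bonds of ring B are cut. The hindered aryl ether oxygen of the target is thus introduced at the very start as a simple O-alkylation of phenol 3 with bromoacetate 4. The 4-hydroxyl of 1 is first alkylated selectively with 2.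

**15 ⇐ 11 + 12; 11 ⇐ 9 + 10; 9 ⇐ 8 + 2; 8 ⇐ 6 + 7.** The vinyl ketone comes from methyl ketone 11 by α-methylenation with 12. The two ortho oxygens of 8 are told apart by their steric environment: the less hindered one is allylated with 2 to give 9, and the other is protected with 10. The pyran is annulated onto 6 with enal 7 at the outset, so that its position is settled before any flavone exists.

## Alternatives that were turned down

**Alternative 1:** Ring A is cut at C4a–C5 and ring C at O1–C2. This unravels the flavone into benzoxepinone A1, which carries a 3,5,7-trioxoheptanoate chain on the carbon α to its ketone.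
- *Forward key step:* Mg(OMe)2 would form the chelated polyenolate of A1. The C4a methylene would attack the ester carbon in a Claisen condensation to give the acylphloroglucinol ring, and acid work-up would close O1–C2 to the 5,7-dihydroxyflavone A2.
- *For it:* Ring A appears with all three oxygens in place. Its two ortho hydroxyls are equivalent, so closing ring C raises no regiochemical question. The flavone oxidation level is built in, so no dehydrogenation and no differentiation of ring A oxygens is needed. On these two points it is stronger than the chosen route.
- *Against it:* A1 is a tetracarbonyl chain next to an enolisable oxepinone and a free tertiary alcohol. Such chains can cyclise in aldol and pyrone modes as well as the Claisen mode, and they must be assembled by polyanion acylations. The stereocentre has to be made earlier in a separate operation. After A2 the dimethylpyran must still be annulated onto a 5,7-dihydroxyflavone, where C6 and C8 compete, and the methoxymethyl ether must be removed by acid next to the new chromene.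
- *Comparison:* The chosen route fixes the pyran position on acetophenone 8 and makes the stereocentre in the ring-forming step. In exchange it accepts one oxidation (step 13) and a three-group protecting scheme.

**Alternative 2:** The C2–C1′ bond is cut, opening the oxepine between ring C and ring B. The precursor is chromone A3, with a free C2–H and a C3 side chain ending in an ortho-bromoaryl ether.
- *Forward key step:* The aryl bromide of A3 would add to zerovalent palladium formed from Pd(OAc)2 and PCy3. Metalation of the chromone C2–H assisted by K2CO3 and pivalic acid, then reductive elimination, would close the seven-membered ring to A4.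
- *For it:* The closing step belongs to a well-studied reaction class (concerted metalation–deprotonation). The chromone with its angular pyran is made beforehand without ortho-oxygen ambiguity, and no redox adjustment follows ring closure. In precedent for the ring-closing event this alternative is stronger than the chosen one.
- *Against it:* The whole stereochemical burden moves into the synthesis of A3. Its aryl ether must be made at a secondary carbon next to a fully substituted carbinol and ortho to bromine, where elimination and attack at the wrong terminus compete. The electron-rich aryl bromide adds slowly, so hot carbonate conditions are needed. A4 still needs cleavage of a methyl ether at O5 and of two methoxymethyl ethers, that is Lewis and protic acid next to the chromene and the tertiary centre.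
- *Comparison:* The chosen route makes the aryl ether bond first, as a simple phenol alkylation, builds the hindered carbinol last by two methyl additions, and ends with a neutral deallylation. What it offers in place of precedent is that ring closure and stereocentre come from one step.

**Alternative 3:** Ring C is cut at C4a–C4, C4–C3 and O1–C2. The three components are ring A aryl iodide A5, CO and benzoxepinone A6.
- *Forward key step:* Under Pd(dba)2 with a wide-bite-angle bisphosphine, the acylpalladium from A5 and CO would acylate the enolate of A6, forming both carbon–carbon bonds of ring C at the 1,3-dicarbonyl level. Acid would then remove the acid-labile groups and close O1–C2 to give A7.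
- *For it:* It is the most convergent plan. The pyran position is fixed in A5. Cyclodehydration of a 1,3-dicarbonyl compound is the most dependable way to a chromone and needs no oxidant, so on this point it is stronger than the flavanone dehydrogenation of the chosen route.
- *Against it:* The acylpalladium carries two ortho substituents on an electron-rich ring and is hindered. Direct arylation without CO and O-acylation of the enolate compete. A6 must be made enantiopure in a separate sequence that includes a seven-membered ring closure. A7 still needs demethylation at O5 by a Lewis acid next to the tertiary alcohol and the chromene.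
- *Comparison:* The chosen route is longer in its linear part after the coupling. It needs no separate enantioselective synthesis of an oxepinone, and it ends with a neutral deprotection.

Key step: step 10

Assumption: the sense of induction of the phosphine–thiourea catalyst in step 7 cannot be fixed by analogy alone; the catalyst enantiomer (from L- or D-valine) that delivers the (S)-carbinol 16 is the one used.

## Route

**Step 1**
Reactants: 1 2,4-dihydroxybenzaldehyde; 2 allyl bromide
Product: 3 4-(allyloxy)-2-hydroxybenzaldehyde
Conditions: allyl bromide (1.05 equiv), KHCO3, MeCN, 60 °C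
Reagents that add atoms: allyl bromide, C=CCBr
Why: Williamson ether synthesis; the 4-hydroxyl is the more acidic and is not tied up in the hydrogen bond to the formyl group, so a weak base alkylates it selectively.

**Step 2**
Reactants: 3 4-(allyloxy)-2-hydroxybenzaldehyde; 4 ethyl bromoacetate
Product: 5 ethyl 2-[5-(allyloxy)-2-formylphenoxy]acetate
Conditions: BrCH2CO2Et, K2CO3, DMF, rt
Reagents that add atoms: ethyl bromoacetate, CCOC(=O)CBr
Why: Williamson O-alkylation of the remaining chelated phenol with a reactive α-halo ester; room temperature avoids the intramolecular aldol condensation to a benzofuran-2-carboxylate.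

**Step 3**
Reactants: 6 2,4,6-trihydroxyacetophenone; 7 3-methylbut-2-enal
Product: 8 1-(5,7-dihydroxy-2,2-dimethyl-2H-chromen-6-yl)ethanone
Conditions: 3-methylbut-2-enal (1.1 equiv), pyridine, 110 °C
Reagents that add atoms: 3-methylbut-2-enal, CC(C)=CC=O
Why: Chromenylation by aldol-type C-alkylation of the phenol, dehydration to an ortho-quinone methide and oxa-6π electrocyclisation; the two ring CH positions are equivalent, and closure through the non-chelated hydroxyl para to the acetyl group should give the 6-acetyl isomer with both chelated hydroxyls left free.

**Step 4**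
Reactants: 8 1-(5,7-dihydroxy-2,2-dimethyl-2H-chromen-6-yl)ethanone; 2 allyl bromide
Product: 9 1-[7-(allyloxy)-5-hydroxy-2,2-dimethyl-2H-chromen-6-yl]ethanone
Conditions: allyl bromide (1.05 equiv), K2CO3, acetone, 50 °C
Reagents that add atoms: allyl bromide, C=CCBr
Why: Williamson ether synthesis; the 5-hydroxyl is flanked by the acetyl group and the peri C4–H and held in the stronger chelate, so one equivalent of halide should alkylate the more accessible 7-hydroxyl.

**Step 5**
Reactants: 9 1-[7-(allyloxy)-5-hydroxy-2,2-dimethyl-2H-chromen-6-yl]ethanone; 10 chloromethyl methyl ether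
Product: 11 1-[7-(allyloxy)-5-(methoxymethoxy)-2,2-dimethyl-2H-chromen-6-yl]ethanone
Conditions: NaH, MeOCH2Cl, DMF, 0 °C to rt
Reagents that add atoms: chloromethyl methyl ether, COCCl
Why: Acetal protection of the hindered chelated phenol after full deprotonation; an ortho-acyl methoxymethyl ether can later be cleaved by mild acid while the allyl ethers stay.

**Step 6**
Reactants: 11 1-[7-(allyloxy)-5-(methoxymethoxy)-2,2-dimethyl-2H-chromen-6-yl]ethanone; 12 N,N-dimethylmethyleneiminium iodide (Eschenmoser's salt)
Product: 15 1-[7-(allyloxy)-5-(methoxymethoxy)-2,2-dimethyl-2H-chromen-6-yl]prop-2-en-1-one, via Mannich base 13 (not isolated), via trimethylammonium iodide 14 (not isolated)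
Conditions: LiN(SiMe3)2, THF, −78 °C; CH2=NMe2+ I−, −78 °C to rt; MeI, CH2Cl2, rt; aq. NaHCO3, rt
Reagents that add atoms: N,N-dimethylmethyleneiminium iodide, C[N+](C)=C.[I-]
Why: α-Methylenation of a methyl ketone: the lithium enolate of the only enolisable position undergoes a Mannich reaction, and quaternisation followed by base-induced elimination of trimethylamine gives the vinyl ketone, which is used at once.

**Step 7**
Reactants: 5 ethyl 2-[5-(allyloxy)-2-formylphenoxy]acetate; 15 1-[7-(allyloxy)-5-(methoxymethoxy)-2,2-dimethyl-2H-chromen-6-yl]prop-2-en-1-one
Product: 16 ethyl 2-{5-(allyloxy)-2-[(1S)-2-{[7-(allyloxy)-5-(methoxymethoxy)-2,2-dimethyl-2H-chromen-6-yl]carbonyl}-1-hydroxyprop-2-en-1-yl]phenoxy}acetate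
Conditions: 1-[3,5-bis(trifluoromethyl)phenyl]-3-[1-(diphenylphosphanyl)-3-methylbutan-2-yl]thiourea (valine-derived, 10 mol%), CHCl3, 0 °C to rt, 15 (1.5 equiv) added over 12 h
Reagents that add atoms: none
Why: Enantioselective Morita–Baylis–Hillman reaction: the phosphine adds to the unhindered β-carbon of 15, the phosphonium enolate attacks aldehyde 5 held by the thiourea hydrogen bonds, and proton transfer with loss of phosphine gives the carbinol; the chiral scaffold fixes the aldehyde face and so sets the (S) centre, and slow addition of 15 holds back its dimerisation.

**Step 8**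
Reactants: 16 (S)-Morita–Baylis–Hillman carbinol ethyl ester
Product: 17 2-{5-(allyloxy)-2-[(1S)-2-{[7-(allyloxy)-5-(methoxymethoxy)-2,2-dimethyl-2H-chromen-6-yl]carbonyl}-1-hydroxyprop-2-en-1-yl]phenoxy}acetic acid
Conditions: LiOH, THF/H2O (3:1), 0 °C; then 1 M HCl to pH 4, 0 °C
Reagents that add atoms: lithium hydroxide, [Li+].[OH-]
Why: Saponification; the aryloxyacetate is an activated, unhindered ester that hydroxide should cleave at 0 °C faster than it adds to the enone, and brief cold acidification to pH 4 spares the methoxymethyl ether.

**Step 9**
Reactants: 17 (S)-hydroxy acid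
Product: 18 (5S)-8-(allyloxy)-5-{3-[7-(allyloxy)-5-(methoxymethoxy)-2,2-dimethyl-2H-chromen-6-yl]-3-oxoprop-1-en-2-yl}-2H-1,4-benzodioxepin-3(5H)-one
Conditions: 2-chloro-1-methylpyridinium iodide, Et3N, CH2Cl2, 40 °C, slow addition (0.002 M)
Reagents that add atoms: none
Why: Mukaiyama lactonisation through the 2-acyloxypyridinium salt under high dilution; the benzo ring and the ether oxygen pre-organise the seven-membered ring, acyl activation leaves the carbinol C–O bond untouched so (S) is retained, and no nucleophilic catalyst is present that could scramble the allylic ester by SN2′ addition.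

**Step 10**
Reactants: 18 (5S)-lactone
Product: 21 (2R)-8-(allyloxy)-4-{[7-(allyloxy)-5-(methoxymethoxy)-2,2-dimethyl-2H-chromen-6-yl]carbonyl}-2,3-dihydro-1-benzoxepine-2-carboxylic acid, via silyl ketene acetal 19 (not isolated), via trimethylsilyl ester 20 (not isolated)
Conditions: Me3SiCl, Et3N, THF, −78 °C; LiN(SiMe3)2 (1.1 equiv), −78 °C to rt; aq. citric acid
Reagents that add atoms: none
Why: Proposed new method: LiN(SiMe3)2 removes a proton from the only enolisable position, the aryloxy-bearing CH2 of the lactone, and Me3SiCl present from the start traps the enolate as cyclic silyl ketene acetal 19, whose O–C=C unit, lactone C–O bond and exocyclic C=CH2 make up the 3-oxa-1,5-diene of an Ireland–Claisen rearrangement; the closest known reactions are the Ireland–Claisen rearrangement of lactone silyl ketene acetals that carry an exocyclic vinyl group, which run through bridged boat transition states, and the SN2′ alkylation of Morita–Baylis–Hillman esters by enolates, neither of which has been run on a lactone of a Morita–Baylis–Hillman carbinol. The [3,3] shift joins the ketene acetal carbon to the methylene terminus, breaks the carbinol C–O bond, moves the alkene into conjugation with the ketone and ring B, and leaves silyl ester 20, which the acidic work-up hydrolyses to 21. The oxepine is closed in a 7-endo-trig sense at the methylene carbon while the ester bridge is expelled from the ring, so a seven-membered lactone becomes a seven-membered cyclic ether. Because the aryl ether links the two reacting termini, the six-atom array can only fold as a boat inside a bicyclo[3.2.2] framework, with the vinyl ketone over the lactone face that bears it. The new bond therefore forms on that face alone, and the (S) carbinol centre, which becomes trigonal, is exchanged for the (R) aryloxy centre. If the enolate instead adds to the enone in a Michael sense and the ketone enolate then expels the carboxylate, the same tether dictates the same face and the same product. The step needs site-selective deprotonation, secured because the ketone has no α-hydrogen, and intramolecular rather than intermolecular bond formation, secured by dilution and by the proximity of the termini; the electron-poor alkene and electron-rich ketene acetal should let it run at or below room temperature, before base can epimerise the new centre.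

**Step 11**
Reactants: 21 (2R)-benzoxepine-2-carboxylic acid; 22 (trimethylsilyl)diazomethane
Product: 23 methyl (2R)-8-(allyloxy)-4-{[7-(allyloxy)-5-(methoxymethoxy)-2,2-dimethyl-2H-chromen-6-yl]carbonyl}-2,3-dihydro-1-benzoxepine-2-carboxylate
Conditions: Me3SiCHN2, PhMe/MeOH (4:1), 0 °C
Reagents that add atoms: (trimethylsilyl)diazomethane, C[Si](C)(C)C=[N+]=[N-]
Why: Esterification through a methyldiazonium carboxylate ion pair under neutral conditions, so the α-aryloxy stereocentre is not exposed to base.

**Step 12**
Reactants: 23 (2R)-methyl ester methoxymethyl ether
Product: 25 2,3-dihydro (flavanone) form of 26 with (R) configuration at the ester-bearing oxepine carbon (mixture of C2/C3 epimers), via hydroxychalcone ester 24 (not isolated)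
Conditions: p-TsOH·H2O (0.2 equiv), MeOH, 50 °C
Reagents that add atoms: none
Why: Acid-catalysed transacetalisation removes the only methoxymethyl group, which is activated by the ortho carbonyl, and the freed phenol adds to the chalcone β-carbon (6-endo-trig oxa-Michael addition) to give the flavanone; the two new centres are destroyed in the next step, and the allyl ethers, chromene and ester should survive.

**Step 13**
Reactants: 25 flavanone methyl ester
Product: 26 methyl ester analogue of 28 in which CO2Me replaces the C(CH3)2OH group (5,4′-di-O-allyl oxepinoflavone, R)
Conditions: DDQ (1.5 equiv), 1,4-dioxane, 90 °C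
Reagents that add atoms: none
Why: Quinone dehydrogenation of a flavanone: hydride is taken from C2, which is benzylic, α to oxygen and conjugated with the two ether oxygens of ring B, and loss of the C3 proton gives the flavone; DDQ is preferred to I2 in hot DMSO, which cleaves aryl allyl ethers, the one ortho to the carbonyl first, and would so expose the second ortho oxygen of ring A to ring-opening and reclosure toward the linear pyranoflavone.

**Step 14**
Reactants: 26 flavone methyl ester; 27 methyllithium
Product: 28 5,4′-di-O-allyl ether of the target
Conditions: CeCl3 (anhydrous, 4 equiv), MeLi (4 equiv), THF, −78 to −40 °C; aq. NH4Cl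
Reagents that add atoms: methyllithium, [Li]C
Why: Double addition of the organocerium reagent to the α-aryloxy ester through the methyl ketone; its low basicity avoids enolisation at the stereocentre, and the ring C carbonyl, a vinylogous ester shielded by the O5-allyl group and the C3 substituent, should react more slowly than the activated ester.

**Step 15**
Reactants: 28 5,4′-di-O-allyl ether of the target
Product: 29 target, (R)-configured oxepinoflavone with free 5- and 4′-hydroxyls
Conditions: Pd(PPh3)4 (5 mol%), morpholine, THF, rt
Reagents that add atoms: none
Why: Tsuji–Trost deallylation: zerovalent palladium ionises each aryl allyl ether to a π-allyl complex that morpholine captures; the conditions are neutral and leave the chromene double bond, the tertiary alcohol and the stereocentre alone.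

## Compound list

1 | 2,4-dihydroxybenzaldehyde | O=Cc1ccc(O)cc1O | starting material
2 | allyl bromide | C=CCBr | starting material
3 | 4-(allyloxy)-2-hydroxybenzaldehyde | O=Cc1ccc(OCC=C)cc1O | intermediate
4 | ethyl bromoacetate | CCOC(=O)CBr | starting material
5 | ethyl 2-[5-(allyloxy)-2-formylphenoxy]acetate | CCOC(=O)COc1cc(OCC=C)ccc1C=O | intermediate
6 | 2,4,6-trihydroxyacetophenone | CC(=O)c1c(O)cc(O)cc1O | starting material
7 | 3-methylbut-2-enal | CC(C)=CC=O | starting material
8 | 1-(5,7-dihydroxy-2,2-dimethyl-2H-chromen-6-yl)ethanone | CC(=O)c1c(O)cc2OC(C)(C)C=Cc2c1O | intermediate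
9 | 1-[7-(allyloxy)-5-hydroxy-2,2-dimethyl-2H-chromen-6-yl]ethanone | CC(=O)c1c(OCC=C)cc2OC(C)(C)C=Cc2c1O | intermediate
10 | chloromethyl methyl ether | COCCl | starting material
11 | 1-[7-(allyloxy)-5-(methoxymethoxy)-2,2-dimethyl-2H-chromen-6-yl]ethanone | CC(=O)c1c(OCC=C)cc2OC(C)(C)C=Cc2c1OCOC | intermediate
12 | N,N-dimethylmethyleneiminium iodide (Eschenmoser's salt) | C[N+](C)=C.[I-] | starting material
13 | 1-[7-(allyloxy)-5-(methoxymethoxy)-2,2-dimethyl-2H-chromen-6-yl]-3-(dimethylamino)propan-1-one (Mannich base) | CN(C)CCC(=O)c1c(OCC=C)cc2OC(C)(C)C=Cc2c1OCOC | intermediate (not isolated)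
14 | 3-[7-(allyloxy)-5-(methoxymethoxy)-2,2-dimethyl-2H-chromen-6-yl]-N,N,N-trimethyl-3-oxopropan-1-aminium iodide | C[N+](C)(C)CCC(=O)c1c(OCC=C)cc2OC(C)(C)C=Cc2c1OCOC.[I-] | intermediate (not isolated)
15 | 1-[7-(allyloxy)-5-(methoxymethoxy)-2,2-dimethyl-2H-chromen-6-yl]prop-2-en-1-one | C=CC(=O)c1c(OCC=C)cc2OC(C)(C)C=Cc2c1OCOC | intermediate
16 | ethyl 2-{5-(allyloxy)-2-[(1S)-2-{[7-(allyloxy)-5-(methoxymethoxy)-2,2-dimethyl-2H-chromen-6-yl]carbonyl}-1-hydroxyprop-2-en-1-yl]phenoxy}acetate | CCOC(=O)COc1cc(OCC=C)ccc1[C@H](O)C(=C)C(=O)c3c(OCC=C)cc4OC(C)(C)C=Cc4c3OCOC | intermediate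
17 | 2-{5-(allyloxy)-2-[(1S)-2-{[7-(allyloxy)-5-(methoxymethoxy)-2,2-dimethyl-2H-chromen-6-yl]carbonyl}-1-hydroxyprop-2-en-1-yl]phenoxy}acetic acid | OC(=O)COc1cc(OCC=C)ccc1[C@H](O)C(=C)C(=O)c3c(OCC=C)cc4OC(C)(C)C=Cc4c3OCOC | intermediate
18 | (5S)-8-(allyloxy)-5-{3-[7-(allyloxy)-5-(methoxymethoxy)-2,2-dimethyl-2H-chromen-6-yl]-3-oxoprop-1-en-2-yl}-2H-1,4-benzodioxepin-3(5H)-one | O=C1COc2cc(OCC=C)ccc2[C@H](O1)C(=C)C(=O)c3c(OCOC)c4C=CC(C)(C)Oc4cc3OCC=C | intermediate
19 | (5S)-8-(allyloxy)-5-{3-[7-(allyloxy)-5-(methoxymethoxy)-2,2-dimethyl-2H-chromen-6-yl]-3-oxoprop-1-en-2-yl}-3-(trimethylsilyloxy)-5H-1,4-benzodioxepine (silyl ketene acetal) | C[Si](C)(C)OC1=COc2cc(OCC=C)ccc2[C@H](O1)C(=C)C(=O)c3c(OCOC)c4C=CC(C)(C)Oc4cc3OCC=C | intermediate (not isolated)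
20 | trimethylsilyl (2R)-8-(allyloxy)-4-{[7-(allyloxy)-5-(methoxymethoxy)-2,2-dimethyl-2H-chromen-6-yl]carbonyl}-2,3-dihydro-1-benzoxepine-2-carboxylate | C[Si](C)(C)OC(=O)[C@H]1CC(C(=O)c3c(OCOC)c4C=CC(C)(C)Oc4cc3OCC=C)=Cc2ccc(OCC=C)cc2O1 | intermediate (not isolated)
21 | (2R)-8-(allyloxy)-4-{[7-(allyloxy)-5-(methoxymethoxy)-2,2-dimethyl-2H-chromen-6-yl]carbonyl}-2,3-dihydro-1-benzoxepine-2-carboxylic acid | OC(=O)[C@H]1CC(C(=O)c3c(OCOC)c4C=CC(C)(C)Oc4cc3OCC=C)=Cc2ccc(OCC=C)cc2O1 | intermediate
22 | (trimethylsilyl)diazomethane | C[Si](C)(C)C=[N+]=[N-] | starting material
23 | methyl (2R)-8-(allyloxy)-4-{[7-(allyloxy)-5-(methoxymethoxy)-2,2-dimethyl-2H-chromen-6-yl]carbonyl}-2,3-dihydro-1-benzoxepine-2-carboxylate | COC(=O)[C@H]1CC(C(=O)c3c(OCOC)c4C=CC(C)(C)Oc4cc3OCC=C)=Cc2ccc(OCC=C)cc2O1 | intermediate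
24 | methyl (2R)-8-(allyloxy)-4-{[7-(allyloxy)-5-hydroxy-2,2-dimethyl-2H-chromen-6-yl]carbonyl}-2,3-dihydro-1-benzoxepine-2-carboxylate | COC(=O)[C@H]1CC(C(=O)c3c(O)c4C=CC(C)(C)Oc4cc3OCC=C)=Cc2ccc(OCC=C)cc2O1 | intermediate (not isolated)
25 | flavanone methyl ester: 2,3-dihydro form of 26, (R) at the ester-bearing oxepine carbon, mixture of epimers at C2 and C3 | CC1(C)C=Cc2c(cc(OCC=C)c3C(=O)C4C(Oc23)c2ccc(OCC=C)cc2O[C@@H](C(=O)OC)C4)O1 | intermediate
26 | flavone methyl ester: the target skeleton with CO2Me in place of C(CH3)2OH and allyl ethers on O5 and O4′, (R) | CC1(C)C=Cc2c(cc(OCC=C)c3c(=O)c4c(oc23)-c2ccc(OCC=C)cc2O[C@@H](C(=O)OC)C4)O1 | intermediate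
27 | methyllithium | [Li]C | starting material
28 | 5,4′-di-O-allyl ether of the target, (R) | CC1(C)C=Cc2c(cc(OCC=C)c3c(=O)c4c(oc23)-c2ccc(OCC=C)cc2O[C@@H](C(C)(C)O)C4)O1 | intermediate
29 | CNP0329736.1, (R)-configured oxepinoflavone with angular dimethylpyran, 5- and 4′-hydroxyls and 2-hydroxypropan-2-yl group | CC1(C)C=Cc2c(cc(O)c3c(=O)c4c(oc23)-c2ccc(O)cc2O[C@@H](C(C)(C)O)C4)O1 | target

## Step count and least certain steps

Total step count: 15. Longest linear sequence: 13 steps (6 → 8 → 9 → 11 → 15 → 16 → 17 → 18 → 21 → 23 → 25 → 26 → 28 → 29); the ring B branch (1 → 3 → 5) joins at step 7.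

**Step 10 (key step, proposed new method).** The most likely failure is that the enolate or its silyl ketene acetal does not fold into the strained bridged boat. It would then add to the enone of a second molecule, or fragment to an aryloxyketene and the allylic alkoxide, giving oligomers or ring-opened material. A second danger is loss of configuration through epimerisation of the new α-aryloxy ester centre by excess base. The fallback uses known chemistry and sets out from 16. The carbinol is acetylated with AcCl and pyridine to the acetate F1. LiN(SiMe3)2 at −78 °C then forms the ester enolate, which closes the oxepine by conjugate addition to the enone and loss of acetate (intramolecular SN2′ alkylation of a Morita–Baylis–Hillman acetate) to give the racemic ethyl ester F2. LiOH hydrolyses it to the racemic acid F3, which is resolved as its salt with (S)-1-phenylethylamine or on a chiral stationary phase. The (R) acid rejoins the route at 21. This fallback gives up the chirality transfer and half the material.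

**Step 7.** The aldehyde is electron-rich and ortho-substituted, so addition to it may be slow. Phosphine-induced dimerisation of 15 could then take over, and facial selectivity may be only moderate. The fallback sets out from 15 and 5. PhSeLi adds to 15 at −78 °C and the lithium enolate is trapped by 5 in an aldol reaction to give the selenide F4. H2O2 with pyridine at 0 °C oxidises selenium, and syn-elimination gives the racemic carbinol F5. Acylative kinetic resolution with isobutyric anhydride and the benzotetramisole enantiomer that acylates the (R) carbinol gives the isobutyrate F6 and leaves the (S) alcohol, which rejoins the route at 16.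

**Step 9.** The hydroxyl is secondary and hindered, so intermolecular esterification to dimers and oligomers may outrun ring closure. The fallback sets out from 16 and skips 17. Intramolecular transesterification in dilute toluene at 80 °C with catalytic Ti(OiPr)4 and 4 Å sieves to take up ethanol would give 18 directly. No new compound is made.

**Step 13.** Hydride abstraction from the hindered C2–H may be slow. The quinone could then begin to oxidise the allyl ether methylenes, or uncyclised 24 could remain unconverted. The fallback sets out from 25. Me3SiOTf with Et3N gives the silyl enol ether F7. Pd(OAc)2 (divalent palladium) in MeCN then effects Saegusa–Ito dehydrosilylation and returns to the route at 26.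

**Step 14.** The reagent may add to the ring C carbonyl as well, or enolise the centre α to the ester or the intermediate methyl ketone with loss of configuration. The fallback sets out from 26 and reverses the last two operations. Pd(PPh3)4 with morpholine first removes both allyl groups to give the diphenol ester F8. Excess MeMgBr in THF at 0 °C is then used: the magnesium chelate of the 5-oxide with the C4 carbonyl shields ring C, and the less basic Grignard reagent adds twice to the ester. Work-up with aqueous NH4Cl gives the target, so this fallback ends at 29.

## Further compounds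

F1 | step 10 | ethyl 2-{2-[(1S)-1-acetoxy-2-{[7-(allyloxy)-5-(methoxymethoxy)-2,2-dimethyl-2H-chromen-6-yl]carbonyl}prop-2-en-1-yl]-5-(allyloxy)phenoxy}acetate | CCOC(=O)COc1cc(OCC=C)ccc1[C@H](OC(C)=O)C(=C)C(=O)c3c(OCC=C)cc4OC(C)(C)C=Cc4c3OCOC
F2 | step 10 | ethyl (±)-8-(allyloxy)-4-{[7-(allyloxy)-5-(methoxymethoxy)-2,2-dimethyl-2H-chromen-6-yl]carbonyl}-2,3-dihydro-1-benzoxepine-2-carboxylate | CCOC(=O)C1CC(C(=O)c3c(OCOC)c4C=CC(C)(C)Oc4cc3OCC=C)=Cc2ccc(OCC=C)cc2O1
F3 | step 10 | (±)-8-(allyloxy)-4-{[7-(allyloxy)-5-(methoxymethoxy)-2,2-dimethyl-2H-chromen-6-yl]carbonyl}-2,3-dihydro-1-benzoxepine-2-carboxylic acid | OC(=O)C1CC(C(=O)c3c(OCOC)c4C=CC(C)(C)Oc4cc3OCC=C)=Cc2ccc(OCC=C)cc2O1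
F4 | step 7 | ethyl 2-{5-(allyloxy)-2-[3-{7-(allyloxy)-5-(methoxymethoxy)-2,2-dimethyl-2H-chromen-6-yl}-1-hydroxy-3-oxo-2-(phenylselanylmethyl)propyl]phenoxy}acetate (diastereomer mixture) | CCOC(=O)COc1cc(OCC=C)ccc1C(O)C(C[Se]c2ccccc2)C(=O)c3c(OCC=C)cc4OC(C)(C)C=Cc4c3OCOC
F5 | step 7 | racemic form of carbinol 16 | CCOC(=O)COc1cc(OCC=C)ccc1C(O)C(=C)C(=O)c3c(OCC=C)cc4OC(C)(C)C=Cc4c3OCOC
F6 | step 7 | (R)-isobutyrate of the carbinol (enantiomeric series of 16) | CCOC(=O)COc1cc(OCC=C)ccc1[C@@H](OC(=O)C(C)C)C(=C)C(=O)c3c(OCC=C)cc4OC(C)(C)C=Cc4c3OCOC
F0 | step 9 | none | none
F7 | step 13 | trimethylsilyl enol ether of flavanone 25 (C3=C4 enol ether, C2 epimer mixture) | CC1(C)C=Cc2c(cc(OCC=C)c3C(O[Si](C)(C)C)=C4C(Oc23)c2ccc(OCC=C)cc2O[C@@H](C(=O)OC)C4)O1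
F8 | step 14 | 5,4′-dihydroxy flavone methyl ester (26 without its allyl groups), (R) | CC1(C)C=Cc2c(cc(O)c3c(=O)c4c(oc23)-c2ccc(O)cc2O[C@@H](C(=O)OC)C4)O1
A1 | alternative 1 | methyl 7-[(2R)-2-(2-hydroxypropan-2-yl)-8-(methoxymethoxy)-5-oxo-2,3,4,5-tetrahydro-1-benzoxepin-4-yl]-3,5,7-trioxoheptanoate | COC(=O)CC(=O)CC(=O)CC(=O)C1C[C@H](C(C)(C)O)Oc2cc(OCOC)ccc2C1=O
A2 | alternative 1 | 5,7-dihydroxy oxepinoflavone core without the dimethylpyran, 4′-O-methoxymethyl ether, (R) | Oc1cc(O)c2c(=O)c3c(oc2c1)-c1ccc(OCOC)cc1O[C@@H](C(C)(C)O)C3
A3 | alternative 2 | angular pyranochromone with free C2–H, 5-O-methyl, C3 side chain (2R)-2-[2-bromo-5-(methoxymethoxy)phenoxy]-3-(methoxymethoxy)-3-methylbutyl | CC1(C)C=Cc2c(cc(OC)c3c(=O)c(C[C@@H](Oc4cc(OCOC)ccc4Br)C(C)(C)OCOC)coc23)O1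
A4 | alternative 2 | target as its 5-O-methyl ether with 4′-O- and tertiary O-methoxymethyl ethers, (R) | CC1(C)C=Cc2c(cc(OC)c3c(=O)c4c(oc23)-c2ccc(OCOC)cc2O[C@@H](C(C)(C)OCOC)C4)O1
A5 | alternative 3 | 6-iodo-7-methoxy-5-(methoxymethoxy)-2,2-dimethyl-2H-chromene | COCOc1c(I)c(OC)cc2OC(C)(C)C=Cc12
A6 | alternative 3 | (2R)-8-(methoxymethoxy)-2-[2-(methoxymethoxy)propan-2-yl]-3,4-dihydro-1-benzoxepin-5(2H)-one | O=C1CC[C@H](C(C)(C)OCOC)Oc2cc(OCOC)ccc12
A7 | alternative 3 | target as its 5-O-methyl ether, (R) | CC1(C)C=Cc2c(cc(OC)c3c(=O)c4c(oc23)-c2ccc(O)cc2O[C@@H](C(C)(C)O)C4)O1
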